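Everything rests on cutting the bond between ring A carbon C1' and ketone carbon C1. The feature exploited is that C1 is an acyl carbon flanked by the oxygen-bearing stereocentre C2, so C1–C2–C3 with ring B is (R)-4-hydroxyphenyllactic acid, D-tyrosine with oxygen for nitrogen, while ring A is a resorcinol whose C1' can be marked by bromine. In one operation an aryllithium is acylated by an N-methoxy-N-methylamide, joining both halves at the ketone oxidation level and leaving C2 untouched. The precursors are 2,4-bis(benzyloxy)-1-bromobenzene and the (R)-amide silylated at O2 and at the ring B phenol; benzyl ethers are later traded for the geranyl ether at O4'.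

Key step: step 5

Remark: C1 is the ketone carbon, C2 the carbinol carbon, C3 the benzylic carbon. Ring A is the resorcinol ring (C1' bears C1; O2' and O4' are its oxygens) and ring B is the 4-hydroxyphenyl ring. C2 of the target is (R), the spatial arrangement of D-tyrosine with oxygen in place of nitrogen, so a deamination with net retention supplies the required enantiomer. TBS = tert-butyldimethylsilyl.

Step 1
Reactants: 1 D-tyrosine
Product: 4 (R)-2-hydroxy-3-(4-hydroxyphenyl)propanoic acid, via diazonium carboxylate 2 (not isolated), via alpha-lactone 3 (not isolated)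
Conditions: NaNO2, 1 M aq. H2SO4, 0 °C to rt
Reagents that add atoms: water, O
Why: Nitrous acid deamination of an alpha-amino acid (diazotisation) should occur with net retention at C2, because the neighbouring carboxylate expels dinitrogen from diazonium 2 with inversion to form alpha-lactone 3 and water then opens 3 at C2 with a second inversion, so the (R) centre of D-tyrosine is carried into 4 and no stereocentre has to be made.

Step 2
Reactants: 4 (R)-2-hydroxy-3-(4-hydroxyphenyl)propanoic acid
Product: 6 (R)-2-hydroxy-3-(4-hydroxyphenyl)-N-methoxy-N-methylpropanamide, via benzotriazol-1-yl active ester 5 (not isolated)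
Conditions: MeNH(OMe)·HCl, EDC·HCl, HOBt, N-methylmorpholine, DMF, 0 °C to rt
Reagents that add atoms: N,O-dimethylhydroxylamine hydrochloride, CNOC.Cl
Why: Carbodiimide amide coupling through active ester 5 should acylate the amine nitrogen in preference to the much less nucleophilic secondary hydroxyl and phenol, so no protection is needed, and an alpha-hydroxy active ester cannot racemise through an oxazolone, which keeps C2 intact.

Step 3
Reactants: 6 (R)-2-hydroxy-3-(4-hydroxyphenyl)-N-methoxy-N-methylpropanamide
Product: 7 (R)-2-(tert-butyldimethylsilyloxy)-3-[4-(tert-butyldimethylsilyloxy)phenyl]-N-methoxy-N-methylpropanamide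
Conditions: TBSCl (2.5 equiv), imidazole, DMF, rt
Reagents that add atoms: tert-butyldimethylsilyl chloride, CC(C)(C)[Si](C)(C)Cl
Why: Silyl ether formation with TBSCl and imidazole should cap the phenol and the secondary alcohol in one operation, which removes both acidic protons before the organolithium step and shields the C2–H bond without touching the stereocentre.

Step 4
Reactants: 8 4-bromoresorcinol
Product: 9 2,4-bis(benzyloxy)-1-bromobenzene
Conditions: BnBr (2.3 equiv), K2CO3, DMF, rt
Reagents that add atoms: benzyl bromide, BrCc1ccccc1
Why: Double Williamson ether synthesis with a reactive benzylic bromide should benzylate both phenols completely while the aryl bromide, which later defines C1', is inert to carbonate base.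

Step 5
Reactants: 9 2,4-bis(benzyloxy)-1-bromobenzene; 7 (R)-2-(tert-butyldimethylsilyloxy)-3-[4-(tert-butyldimethylsilyloxy)phenyl]-N-methoxy-N-methylpropanamide
Product: 12 (R)-1-[2,4-bis(benzyloxy)phenyl]-2-(tert-butyldimethylsilyloxy)-3-[4-(tert-butyldimethylsilyloxy)phenyl]propan-1-one, via 2,4-bis(benzyloxy)phenyllithium 10 (not isolated), via lithium hemiaminal chelate 11 (not isolated)
Conditions: 9 (1.3 equiv), n-BuLi (1.25 equiv), THF, −78 °C, 30 min; then 7 (1.0 equiv) in THF, −78 °C; sat. aq. NH4Cl, −78 °C to rt
Reagents that add atoms: none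
Why: Bromine–lithium exchange on 9 at −78 °C gives aryllithium 10 with the carbanion at C1', ortho to one benzyloxy group and para to the other, so the position of the halogen and not any directing effect decides the ring A regiochemistry. Carbonyl addition of 10 to amide 7 forms tetrahedral adduct 11, in which lithium is chelated between the new alkoxide oxygen and the N-methoxy oxygen; 11 survives until the cold aqueous quench and only then collapses to ketone 12, which therefore never meets the organolithium and cannot add a second time. The closest known reaction type is the Weinreb ketone synthesis with alpha-silyloxy N-methoxy-N-methylamides and aryllithium reagents. No ring is closed and no stereocentre is created, since the hemiaminal carbon of 11 is lost on collapse and C2 is carried over from 7. The selectivity required is addition to the carbonyl over proton abstraction at C2 or at the N-methoxy group, and it is secured by the low temperature, by the bulky silyloxy group that shields the C2–H bond, and by keeping n-BuLi just below one equivalent relative to 9 so that no free alkyllithium is present. The benzyl ethers and the aryl silyl ether should tolerate 10 at −78 °C, where benzylic metalation and attack at silicon are slow.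

Step 6
Reactants: 12 (R)-1-[2,4-bis(benzyloxy)phenyl]-2-(tert-butyldimethylsilyloxy)-3-[4-(tert-butyldimethylsilyloxy)phenyl]propan-1-one
Product: 13 (R)-2-(tert-butyldimethylsilyloxy)-3-[4-(tert-butyldimethylsilyloxy)phenyl]-1-(2,4-dihydroxyphenyl)propan-1-one
Conditions: H2 (1 atm), 10% Pd/C, EtOAc, rt
Reagents that add atoms: none
Why: Catalytic hydrogenolysis of aryl benzyl ethers over Pd/C in ethyl acetate is fast compared with reduction of the hindered, electron-rich aryl ketone and leaves silyl ethers and C2 untouched, so both ring A hydroxyls should be freed.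

Step 7
Reactants: 13 (R)-2-(tert-butyldimethylsilyloxy)-3-[4-(tert-butyldimethylsilyloxy)phenyl]-1-(2,4-dihydroxyphenyl)propan-1-one; 14 geranyl bromide
Product: 15 (R)-2-(tert-butyldimethylsilyloxy)-3-[4-(tert-butyldimethylsilyloxy)phenyl]-1-{4-[(2E)-3,7-dimethylocta-2,6-dien-1-yloxy]-2-hydroxyphenyl}propan-1-one
Conditions: 14 (1.1 equiv), K2CO3 (1.2 equiv), acetone, rt
Reagents that add atoms: none
Why: Williamson ether synthesis should take place at O4' only, because the 4'-hydroxyl para to the ketone is the most acidic and unencumbered while the 2'-hydroxyl is tied up in a hydrogen bond to the ketone oxygen, and one equivalent of K2CO3 in acetone at room temperature is mild enough to spare the aryl silyl ether and the C2–H bond.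

Step 8
Reactants: 15 (R)-2-(tert-butyldimethylsilyloxy)-3-[4-(tert-butyldimethylsilyloxy)phenyl]-1-{4-[(2E)-3,7-dimethylocta-2,6-dien-1-yloxy]-2-hydroxyphenyl}propan-1-one
Product: 16 (R)-1-{4-[(2E)-3,7-dimethylocta-2,6-dien-1-yloxy]-2-hydroxyphenyl}-2-hydroxy-3-(4-hydroxyphenyl)propan-1-one (target)
Conditions: TBAF, AcOH (1:1, excess), THF, 0 °C to rt
Reagents that add atoms: none
Why: Fluoride-mediated desilylation, driven by the strength of the Si–F bond, should cleave the aryl and the secondary silyl ether, and the acetic acid buffer keeps alkoxide and phenoxide from building up, so the freed alpha-hydroxy ketone should not enolise at C2 and the acid-sensitive geranyl ether is not exposed to strong acid.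

Compound list
1 | D-tyrosine, (R)-2-amino-3-(4-hydroxyphenyl)propanoic acid | N[C@H](Cc1ccc(O)cc1)C(=O)O | starting material
2 | (R)-2-diazonio-3-(4-hydroxyphenyl)propanoate (diazonium carboxylate) | N#[N+][C@H](Cc1ccc(O)cc1)C(=O)[O-] | intermediate
3 | (S)-3-(4-hydroxybenzyl)oxiran-2-one (alpha-lactone) | O=C1O[C@H]1Cc1ccc(O)cc1 | intermediate
4 | (R)-2-hydroxy-3-(4-hydroxyphenyl)propanoic acid | O[C@H](Cc1ccc(O)cc1)C(=O)O | intermediate
5 | benzotriazol-1-yl (R)-2-hydroxy-3-(4-hydroxyphenyl)propanoate (active ester) | O[C@H](Cc1ccc(O)cc1)C(=O)On1nnc2ccccc12 | intermediate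
6 | (R)-2-hydroxy-3-(4-hydroxyphenyl)-N-methoxy-N-methylpropanamide | CON(C)C(=O)[C@H](O)Cc1ccc(O)cc1 | intermediate
7 | (R)-2-(tert-butyldimethylsilyloxy)-3-[4-(tert-butyldimethylsilyloxy)phenyl]-N-methoxy-N-methylpropanamide | CON(C)C(=O)[C@H](O[Si](C)(C)C(C)(C)C)Cc1ccc(O[Si](C)(C)C(C)(C)C)cc1 | intermediate
8 | 4-bromoresorcinol (4-bromobenzene-1,3-diol) | Oc1ccc(Br)c(O)c1 | starting material
9 | 2,4-bis(benzyloxy)-1-bromobenzene | Brc1ccc(OCc2ccccc2)cc1OCc1ccccc1 | intermediate
10 | 2,4-bis(benzyloxy)phenyllithium | [Li]c1ccc(OCc2ccccc2)cc1OCc1ccccc1 | intermediate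
11 | lithium (2R)-1-[2,4-bis(benzyloxy)phenyl]-1-[methoxy(methyl)amino]-2-(tert-butyldimethylsilyloxy)-3-[4-(tert-butyldimethylsilyloxy)phenyl]propan-1-olate (hemiaminal chelate, C1 undefined) | CON(C)C(O[Li])(c1ccc(OCc2ccccc2)cc1OCc1ccccc1)[C@H](O[Si](C)(C)C(C)(C)C)Cc1ccc(O[Si](C)(C)C(C)(C)C)cc1 | intermediate
12 | (R)-1-[2,4-bis(benzyloxy)phenyl]-2-(tert-butyldimethylsilyloxy)-3-[4-(tert-butyldimethylsilyloxy)phenyl]propan-1-one | O=C(c1ccc(OCc2ccccc2)cc1OCc1ccccc1)[C@H](O[Si](C)(C)C(C)(C)C)Cc1ccc(O[Si](C)(C)C(C)(C)C)cc1 | intermediate
13 | (R)-2-(tert-butyldimethylsilyloxy)-3-[4-(tert-butyldimethylsilyloxy)phenyl]-1-(2,4-dihydroxyphenyl)propan-1-one | O=C(c1ccc(O)cc1O)[C@H](O[Si](C)(C)C(C)(C)C)Cc1ccc(O[Si](C)(C)C(C)(C)C)cc1 | intermediate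
14 | geranyl bromide, (2E)-1-bromo-3,7-dimethylocta-2,6-diene | CC(C)=CCC/C(C)=C/CBr | starting material
15 | (R)-2-(tert-butyldimethylsilyloxy)-3-[4-(tert-butyldimethylsilyloxy)phenyl]-1-{4-[(2E)-3,7-dimethylocta-2,6-dien-1-yloxy]-2-hydroxyphenyl}propan-1-one | CC(C)=CCC/C(C)=C/COc1ccc(C(=O)[C@H](O[Si](C)(C)C(C)(C)C)Cc2ccc(O[Si](C)(C)C(C)(C)C)cc2)c(O)c1 | intermediate
16 | (R)-1-{4-[(2E)-3,7-dimethylocta-2,6-dien-1-yloxy]-2-hydroxyphenyl}-2-hydroxy-3-(4-hydroxyphenyl)propan-1-one | CC(C)=CCC/C(C)=C/COc1ccc(C(=O)[C@H](O)Cc2ccc(O)cc2)c(O)c1 | target

Total step count: 8 (the one-pot exchange and acylation counted as one step).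
Longest linear sequence: 7 steps (steps 1, 2, 3, 5, 6, 7, 8, from D-tyrosine to the target); step 4 is a one-step branch that joins in step 5.

Steps most likely to fail

Step 5. The aryllithium may act as a base instead of a nucleophile, abstracting the C2 proton (erosion of enantiopurity) or a proton of the N-methoxy group (fragmentation of the amide). If the exchange mixture warms, metalation of the ortho benzylic position followed by [1,2]-Wittig rearrangement may consume the nucleophile. The fallback sets out from 7 and 9. Amide 7 would be reduced with i-Bu2AlH in THF at −78 °C to (R)-2-(tert-butyldimethylsilyloxy)-3-[4-(tert-butyldimethylsilyloxy)phenyl]propanal F1. Aryllithium 10, made from 9 as before, would then add at −78 °C to this far more electrophilic carbonyl, so that addition outruns proton transfer, to give (2R)-1-[2,4-bis(benzyloxy)phenyl]-2-(tert-butyldimethylsilyloxy)-3-[4-(tert-butyldimethylsilyloxy)phenyl]propan-1-ol F2 as a mixture of C1 epimers. Dess–Martin oxidation buffered with NaHCO3 in CH2Cl2 would erase the C1 centre and bring the sequence back to the route at 12.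

Step 7. The ring A phenoxide may pull the silyl group off the ring B phenol, which would then be alkylated as well. A second alkylation at O2' or slow base-induced epimerisation at C2 are further possibilities. The fallback sets out from 13 and replaces the basic alkylation by a Mitsunobu etherification with geraniol, PPh3 and diisopropyl azodicarboxylate in THF at 0 °C to rt. No base is present, and only the most acidic, unchelated 4'-hydroxyl should be engaged. This fallback makes no new compound (F0) and comes back to the route at 15.

Step 8. Cleavage of the hindered secondary silyl ether next to the ketone may be slow under buffered fluoride. Forcing it with unbuffered fluoride would invite enolisation of the alpha-hydroxy ketone, with loss of configuration at C2 or alpha-ketol transposition. The fallback sets out from 15 and unmasks in two chemoselective stages that never generate a basic species. KHF2 in MeOH at rt should remove only the phenolic silyl group, giving (R)-2-(tert-butyldimethylsilyloxy)-1-{4-[(2E)-3,7-dimethylocta-2,6-dien-1-yloxy]-2-hydroxyphenyl}-3-(4-hydroxyphenyl)propan-1-one F3. HF·pyridine with added pyridine in THF, 0 °C to rt, would then cleave the secondary silyl ether and come back to the route at 16.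

Further compounds
F1 | step 5 | (R)-2-(tert-butyldimethylsilyloxy)-3-[4-(tert-butyldimethylsilyloxy)phenyl]propanal | O=C[C@H](O[Si](C)(C)C(C)(C)C)Cc1ccc(O[Si](C)(C)C(C)(C)C)cc1
F2 | step 5 | (2R)-1-[2,4-bis(benzyloxy)phenyl]-2-(tert-butyldimethylsilyloxy)-3-[4-(tert-butyldimethylsilyloxy)phenyl]propan-1-ol (both C1 epimers) | OC(c1ccc(OCc2ccccc2)cc1OCc1ccccc1)[C@H](O[Si](C)(C)C(C)(C)C)Cc1ccc(O[Si](C)(C)C(C)(C)C)cc1
F0 | step 7 | none | none
F3 | step 8 | (R)-2-(tert-butyldimethylsilyloxy)-1-{4-[(2E)-3,7-dimethylocta-2,6-dien-1-yloxy]-2-hydroxyphenyl}-3-(4-hydroxyphenyl)propan-1-one | CC(C)=CCC/C(C)=C/COc1ccc(C(=O)[C@H](O[Si](C)(C)C(C)(C)C)Cc2ccc(O)cc2)c(O)c1
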